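Readings and results are simulated with made-up constants; the scatter is artificial.

With a small charge of free catalyst, 0.1 mol% here, elm and ash differ by their time.

all flasks: left-handed substrate 0.13 M; right-handed substrate 0.13 M
- alpha: reagent 0.80 equiv; free catalyst 0.067 mol%; run made earlier
- theta: reagent 0.80 equiv; free catalyst 0.15 mol%; run made earlier
- elm: reagent 0.800 equiv; free catalyst 0.1 mol%; time 4.0 h
- ash: reagent 0.800 equiv; free catalyst 0.1 mol%; time 6.0 h

| run | time / h | right-handed substrate / % | left-handed substrate / % | left-handed product / % |
|---|---|---|---|---|
| alpha | 0.333 | 48.2 | 42.3 | 8.5 |
| alpha | 0.500 | 47.5 | 38.1 | 11.3 |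
| alpha | 0.833 | 46.0 | 36.1 | 14.1 |
| alpha | 1.33 | 45.5 | 33.0 | 16.3 |
| alpha | 2.50 | 44.8 | 30.7 | 19.3 |
| alpha | 4.00 | 45.0 | 29.3 | 20.2 |
| theta | 0.667 | 44.3 | 30.5 | 19.8 |
| theta | 1.33 | 44.3 | 26.3 | 22.9 |
| theta | 2.00 | 43.8 | 25.7 | 23.9 |
| theta | 2.50 | 44.0 | 25.8 | 24.6 |
| theta | 3.00 | 43.9 | 25.4 | 24.3 |
| theta | 4.00 | 43.6 | 25.8 | 24.4 |

(scatter of a reading: 0.5 percentage points)

- the winner by excess of right-handed substrate over left-handed substrate among what is left of the two; "neither" if no more than 2 percentage points parts them (elm / ash / neither)
- excess of right-handed substrate over left-handed substrate among what is left of the two at the end, elm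
- excess of right-handed substrate over left-handed substrate among what is left of the two at the end, ash

- free catalyst is single-handed; left-handed substrate and right-handed substrate are mirror images of each other, charged as a racemate, each of them at the stated concentration
- an excess is the difference of the two amounts in percent of their sum
- an excess is below zero if the other one leads

1. Let f be the fraction of a substrate's own charge still there. Theta's last reading gives 4.83 for the selectivity factor s, which is ln f of the left-handed substrate over ln f of the right-handed substrate. Alpha's last reading gives 5.07; both carry the scatter. So f of the right-handed substrate is f of the left-handed substrate to the power 1/s.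

2. The bench rule says one reagent takes one substrate, so the two losses add up to the reagent charge. In a first round, give the reagent to the left-handed substrate: f is 0.200, and s makes the excess 56.4%. In a second round, take the right-handed loss back out of that: f is 0.483, and the excess is 28.1%.

3. The border shows in theta: its two losses reach 0.765 of its reagent charge and stay within the scatter after 2.00 h. Theta's excess reads 25.6%, lower than either round, so the rule stops working there.

4. Instead, read ln f of the left-handed substrate between alpha and theta against log loading, with power 0.265. For elm, f is 0.552, and s gives an excess of 23.1%. Theta's flat tail suggests little gain for ash, so you expect neither.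

5. The forecast says neither, with 23.4% for elm, a little above your figure, and 23.8% for ash. It holds that “the stall is not reagent exhaustion”.

The flask gives neither: 23.6% for elm and 23.8% for ash.

    reagent + free catalyst + right-handed substrate → free catalyst + right-handed product (k = 302 M⁻² min⁻¹)
    2 reagent → homo dimer (k = 0.102 M⁻¹ min⁻¹)
    2 free catalyst → spent catalyst (k = 5.62 M⁻¹ min⁻¹)
    reagent + free catalyst + left-handed substrate → free catalyst + left-handed product (k = 1470 M⁻² min⁻¹)

Elm at 4.00 h keeps 55% of its left-handed substrate, so s gives 88.4% of its right-handed substrate, against 88% in the flask. Elm then holds 0.83% of its reagent and 74.0% of its free catalyst. Elm's excess has moved 5 points at 1.00 equiv of reagent, or at 0.2 mol% of free catalyst. The neighbouring flask, the same as elm but with 3.20 equiv of reagent, ends with 8.50% left-handed substrate. There s gives 34.6% right-handed substrate against 34.7%, and an excess of 60.6% against 60.7%.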